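The pitfall is to read an equilibrium constant as an amount in the flask.

| flask | starting material | partner | protic impurity | time | remark |
|---|---|---|---|---|---|
| green | 0.22 M | 1.20 equiv | 0.0110 M | 5.0 h | a closed flask charged with all of it at once and left for 5.0 h |
| teal | 0.22 M | 1.20 equiv | 0.0110 M | 5.0 h | a tube with plug flow, the mixed feed as stated, residence time 5.0 h |
| red | 0.22 M | 1.20 equiv | 0.0110 M |  | one stirred flow tank at steady state, fed with the mixture as stated, mean residence time 5.0 h |
| violet | 0.22 M | 1.20 equiv (fed, over 5.00 h) | 0.0110 M | 5.0 h | a stirred flask in which partner is dosed at a steady rate over 5.00 h without added volume, worked up at 5.0 h |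

    starting material ⇌ open intermediate (K1 = 0.14, k1 = 0.024 min⁻¹)
    partner → second intermediate (k2 = 0.055 min⁻¹)
    open intermediate + second intermediate → product (k3 = 0.29 M⁻¹ min⁻¹)
    starting material + protic impurity → quenched substrate (k4 = 42 M⁻¹ min⁻¹)

- the set-up with the highest amount of open intermediate at the outlet or at the end, in percent of the starting material put in ("none" if the first two lie within 2 percentage points) (green / teal / red / violet / none)
- amount of open intermediate at the outlet or at the end, in percent of the starting material put in, green
- amount of open intermediate at the outlet or at the end, in percent of the starting material put in, teal
- amount of open intermediate at the outlet or at the end, in percent of the starting material put in, red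
- amount of open intermediate at the outlet or at the end, in percent of the starting material put in, violet

Write A for starting material, I for open intermediate and J for second intermediate. We carry the closing constant kb: 0.171 min⁻¹, the opening constant divided by the equilibrium constant. Opening and closing relax with a half-life of 3.55 min, far shorter than the run of 5.0 h, so I keeps pace with A. A constant of 0.14 then seems to promise 12.3% of the charge as I in green, yet our reckoning ends elsewhere.

Closing and the step to product both remove I, so the steady-state ratio is

r = I/A = 0.024 min⁻¹ / (kb + 0.29 M⁻¹ min⁻¹ × J).

In green the impurity takes its own 0.0110 M of A early: the half-life of A by that step, with the impurity held at its charge, is 1.5 min, shorter than the 0.48 h by the forward rate of opening. Partner turns into J with a half-life of 0.21 h, shorter than the run. This leaves: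

pool p = A + I = 0.209 M
J at the start = 0.264 M
J minus p, constant = 0.0550 M

At a middling J of 0.160 M, r = 0.110, so the open share of the pool is 0.0993. Integrating the pool's loss gives:

J/p at the end = 2.03
p at the end = 0.0533 M
J at the end = 0.108 M
r at the end = 0.118
I at the end = 0.00564 M, or 2.56% of the charge

So 12.3% and 2.56% stand together: at the end I is still 0.106 of the pool, but the pool is down from 0.209 M to 0.0533 M. Teal is the same mixture aged the same time along a tube, so we expect the same figure. For red and violet we commit to no number.

The forecast gave 2.7% for green, 2.7% for teal, 4.4% for red and 4.8% for violet, with best none; its grounds for the last two were that “the stirred tank and dosed flask retain more substrate and so more open intermediate”. Our green figure lies slightly below its value.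

The simulation gives 2.70% for green, 2.70% for teal, 4.38% for red and 4.84% for violet, with best none.

At the end of violet, A stands at 41.9% and J at 0.142 M, so r gives 4.74% against the simulated 4.84%. The neighbouring flask is violet with 0.480 equiv of partner. There J ends at 0.0479 M, r is higher than in violet at 0.130, and A stands at 63.4%, which gives 8.23%. That flask reads 8.29%.

The rate constants were chosen freely.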